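We decide to keep one account for L in the flask: what is left free, what is read as Q, and a remainder for whatever else took it.

| setting | north | south | flask |
|---|---|---|---|
| L | 0.050 M | 0.050 M | 0.050 M |
| D | 5 mM | 5 mM | 5.00 mM |
| X | 0.014 M | 0.022 M | 0.0100 M |
| remark | run made earlier | run made earlier |  |
| time |  |  | 2.5 h |

- north (time / min: L / %, Q / %): 8.00: 89.1, 6.2; 12.0: 84.0, 6.9; 15.0: 81.2, 7.2; 25.0: 69.6, 10.7; 40.0: 58.4, 16.5; 60.0: 44.1, 25.6; 90.0: 30.4, 32.1
- south (time / min: L / %, Q / %): 8.00: 90.4, 4.7; 12.0: 83.6, 7.6; 15.0: 79.5, 7.9; 25.0: 70.7, 13.1; 40.0: 56.4, 19.7; 60.0: 41.8, 24.8; 90.0: 28.4, 31.1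

(standard deviation of a reading: 1 percentage point)

- D is the free proton; pH is minus the decimal logarithm of its molar concentration
- a reading or a percentage of Q counts all its forms, free or not
- what has gone from L into another species counts as reacted, even if it can come back
- a reading of L is of its free form alone

* part of the L that has reacted at 2.5 h
* pH of the solution at 2.5 h

1. The last readings give a first-order constant for L, the logarithm of charged over left, divided by time: 0.0132 min⁻¹ in north, 0.0140 min⁻¹ in south.

2. The difference between them, divided by the difference in X, gives s, the gain in that constant per molar of X: 5.67 M⁻¹ h⁻¹. It is a rough reading, since it carries the scatter of both runs.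

3. Moving from north to the X of the flask gives 0.0129 min⁻¹, so our first entry is free L at 14.5 % and 85.5 % reacted.

4. We put that answer back into the account. North shows Q as 46.1 % of the L lost, so the flask books 39.4 % as Q and 46.1 % as remainder.

5. The remainder cannot be X alone if one X takes one L: in north it is 18.8 mM, more than the 0.014 M of X charged.

6. We book D as unspent, so the pH is that of its charge.

The forecast gives 85 % (81 % to 88.5 %) and pH 2.32 (2.28 to 2.5), holding that “Steady kinetics suggest D is barely consumed”.

The flask gives 83.7 % reacted at pH 2.30, with 16 % of L free against our 14.5 %, and D at 100 % of its charge.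

    L → G + Q (k = 0.110 h⁻¹)
    G ⇌ J + D, settled at all times (K = 1.00 × 10⁻⁷ M)
    L + D → G + D + Q (k = 52.0 M⁻¹ h⁻¹)
    L + Q ⇌ E, settled at all times (K = 820 M⁻¹)
    L + X → Z (k = 8.20 M⁻¹ h⁻¹)

In the flask, s books 7.35 % of the constant to X, and at 2.50 h the half-life of L by L + D into G + D + Q is 2.7 h, shorter than the 13 h by L + X into Z. Carried to a neighbour flask charged with 0.040 M of X, all else as in the flask, s gives 0.0157 min⁻¹ and so 90.5 % reacted, and that neighbour gives 88.8 %.

The earlier runs and the new flask are simulated with constants of no real substance, and the scatter is random.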